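The target is cut at the bond between the benzylic CH2 on the aspidinol-type outer ring (bridge carbon between OMe and OH) and C5 of the central acetylphloroglucinol ring. The key step exploits that carbon, the central ring's last CH, enol-like and flanked by two OH groups: the Mannich base of aspidinol loses dimethylamine to a dearomatised ortho-quinone methide, which this CH of a methylene-bridged dimer (core already carrying the other arm) captures; C–C bond formation rearomatises both rings with every phenol unprotected. Both outer rings are the same 5-methoxy-4-methylresorcinol nucleus with butanoyl and bridge positions exchanged, so one Hoesch acylation supplies both ketones.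

Key step: step 6

Remark: the target has no stereocentre and no other stereogenic element, so it is achiral and no enantiocontrol is needed; the two starting materials are taken as catalogue compounds.

Step 1
Reactants: 1 2,4-dihydroxy-6-methoxybenzaldehyde
Product: 3 5-methoxy-4-methylbenzene-1,3-diol, via benzylic alcohol 2 (not isolated)
Conditions: H2 (1 atm), 10% Pd/C, AcOH, rt
Reagents that add atoms: none
Why: Catalytic hydrogenation of the aryl aldehyde to the benzylic alcohol 2 and hydrogenolysis of its C–O bond, which the ortho- and para-OH groups make especially easy, should give the methylarene while the ring, the phenols and the aryl methyl ether stay untouched (benzylic hydrogenolysis).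

Step 2
Reactants: 3 5-methoxy-4-methylbenzene-1,3-diol
Product: 6 1-(4,6-dihydroxy-2-methoxy-3-methylphenyl)butan-1-one and 7 1-(2,6-dihydroxy-4-methoxy-3-methylphenyl)butan-1-one (aspidinol), via para-hydroxy ketiminium chloride 4 (not isolated), via bis-ortho-hydroxy ketiminium chloride 5 (not isolated)
Conditions: PrCN (1.2 equiv), ZnCl2 (0.3 equiv), HCl (g), Et2O, 0 °C; then H2O, 100 °C; both ketones isolated on silica gel
Reagents that add atoms: butyronitrile (CCCC#N); water (O)
Why: Hoesch ketone synthesis, in which the HCl-activated nitrile should acylate both free ring positions of 3 (the CH between OH and OMe, para to the other OH, leads to 6 and the CH between the two OH groups leads to 7), the ketiminium salts 4 and 5 resist a second acylation and are hydrolysed to the ketones, and, because the target needs one ring of each kind, no regiocontrol is required but only a separation that the free para-OH of 6 should make straightforward.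

Step 3
Reactants: 6 1-(4,6-dihydroxy-2-methoxy-3-methylphenyl)butan-1-one
Product: 8 1-{3-[(dimethylamino)methyl]-2,4-dihydroxy-6-methoxy-5-methylphenyl}butan-1-one
Conditions: CH2(NMe2)2 (1.2 equiv), 1,4-dioxane, 0 °C → rt; volatiles evaporated
Reagents that add atoms: bis(dimethylamino)methane (CN(C)CN(C)C)
Why: Phenol Mannich reaction with the aminal as aminomethyl donor, in which the acidic acylphloroglucinol protonates the aminal and the single unsubstituted ring carbon of 6, between its two OH groups, takes up CH2NMe2 to give a zwitterionic base that is stable at room temperature.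

Step 4
Reactants: 8 1-{3-[(dimethylamino)methyl]-2,4-dihydroxy-6-methoxy-5-methylphenyl}butan-1-one; 9 1-(2,4,6-trihydroxyphenyl)ethan-1-one (2,4,6-trihydroxyacetophenone, 4 equiv)
Product: 11 1-{3-[(3-acetyl-2,4,6-trihydroxyphenyl)methyl]-2,4-dihydroxy-6-methoxy-5-methylphenyl}butan-1-one, via ortho-quinone methide 10 (not isolated)
Conditions: 1,4-dioxane, 90 °C, Ar sweep; excess 9 removed by aqueous wash and chromatography
Reagents that add atoms: none
Why: Mannich-base (ortho-quinone methide) C-alkylation, a vinylogous Michael addition in which loss of Me2NH from 8 gives 10, one of the two equivalent ring CH positions of 9 captures it with rearomatisation, and the fourfold excess of 9 should keep the second CH free.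

Step 5
Reactants: 7 1-(2,6-dihydroxy-4-methoxy-3-methylphenyl)butan-1-one (aspidinol)
Product: 12 1-{3-[(dimethylamino)methyl]-2,6-dihydroxy-4-methoxy-5-methylphenyl}butan-1-one
Conditions: CH2(NMe2)2 (1.2 equiv), 1,4-dioxane, 0 °C → rt; volatiles evaporated
Reagents that add atoms: bis(dimethylamino)methane (CN(C)CN(C)C)
Why: Phenol Mannich reaction as in step 3, here at the single unsubstituted ring carbon of 7, which lies between OMe and OH, so that only one regioisomer can form.

Step 6
Reactants: 12 1-{3-[(dimethylamino)methyl]-2,6-dihydroxy-4-methoxy-5-methylphenyl}butan-1-one (1.15 equiv); 11 1-{3-[(3-acetyl-2,4,6-trihydroxyphenyl)methyl]-2,4-dihydroxy-6-methoxy-5-methylphenyl}butan-1-one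
Product: 14 1-{3-[(3-butanoyl-2,4-dihydroxy-6-methoxy-5-methylphenyl)methyl]-5-[(3-butanoyl-2,6-dihydroxy-4-methoxy-5-methylphenyl)methyl]-2,4,6-trihydroxyphenyl}ethan-1-one (CNP0184345.0), via ortho-quinone methide 13 (not isolated)
Conditions: 1,4-dioxane, 90 °C, Ar sweep
Reagents that add atoms: none
Why: Warming the zwitterionic Mannich base 12 expels dimethylamine from the phenoxide next to the CH2NMe2 carbon (E1cB-type) and gives the dearomatised ortho-quinone methide 13; C5 of the central ring of 11, an enol-like carbon flanked by two OH groups, adds to its exocyclic CH2, and tautomerisation restores both aromatic rings. The closest known reaction type is the Mannich-base (ortho-quinone methide) C-alkylation of phloroglucinols, a vinylogous Michael addition that is the standard way to methylene-bridged acylphloroglucinols. No ring is closed and no stereocentre is formed. The step needs C- over O-alkylation, which follows because O-adducts revert to 13 while the C-adduct aromatises irreversibly. It needs one quinone methide only, which the substrate secures because the aminomethyl carbon of 12 has a single OH neighbour (the other neighbour is OMe). It needs cross- and not homo-coupling, which is secured because 12 has no free ring position and 11 has exactly one.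

Compound list

1 | 2,4-dihydroxy-6-methoxybenzaldehyde | COc1cc(O)cc(O)c1C=O | starting material
2 | 4-(hydroxymethyl)-5-methoxybenzene-1,3-diol | COc1cc(O)cc(O)c1CO | intermediate
3 | 5-methoxy-4-methylbenzene-1,3-diol | COc1cc(O)cc(O)c1C | intermediate
4 | 1-(4,6-dihydroxy-2-methoxy-3-methylphenyl)butan-1-iminium chloride | CCCC(=[NH2+])c1c(OC)c(C)c(O)cc1O.[Cl-] | intermediate
5 | 1-(2,6-dihydroxy-4-methoxy-3-methylphenyl)butan-1-iminium chloride | CCCC(=[NH2+])c1c(O)c(C)c(OC)cc1O.[Cl-] | intermediate
6 | 1-(4,6-dihydroxy-2-methoxy-3-methylphenyl)butan-1-one | CCCC(=O)c1c(OC)c(C)c(O)cc1O | intermediate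
7 | 1-(2,6-dihydroxy-4-methoxy-3-methylphenyl)butan-1-one (aspidinol) | CCCC(=O)c1c(O)c(C)c(OC)cc1O | intermediate
8 | 1-{3-[(dimethylamino)methyl]-2,4-dihydroxy-6-methoxy-5-methylphenyl}butan-1-one | CCCC(=O)c1c(OC)c(C)c(O)c(CN(C)C)c1O | intermediate
9 | 1-(2,4,6-trihydroxyphenyl)ethan-1-one (2,4,6-trihydroxyacetophenone) | CC(=O)c1c(O)cc(O)cc1O | starting material
10 | 4-butanoyl-3-hydroxy-5-methoxy-6-methyl-2-methylidenecyclohexa-3,5-dien-1-one | CCCC(=O)C1=C(O)C(=C)C(=O)C(C)=C1OC | intermediate
11 | 1-{3-[(3-acetyl-2,4,6-trihydroxyphenyl)methyl]-2,4-dihydroxy-6-methoxy-5-methylphenyl}butan-1-one | CCCC(=O)c1c(OC)c(C)c(O)c(Cc2c(O)cc(O)c(C(C)=O)c2O)c1O | intermediate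
12 | 1-{3-[(dimethylamino)methyl]-2,6-dihydroxy-4-methoxy-5-methylphenyl}butan-1-one | CCCC(=O)c1c(O)c(C)c(OC)c(CN(C)C)c1O | intermediate
13 | 2-butanoyl-3-hydroxy-5-methoxy-4-methyl-6-methylidenecyclohexa-2,4-dien-1-one | CCCC(=O)C1=C(O)C(C)=C(OC)C(=C)C1=O | intermediate
14 | 1-{3-[(3-butanoyl-2,4-dihydroxy-6-methoxy-5-methylphenyl)methyl]-5-[(3-butanoyl-2,6-dihydroxy-4-methoxy-5-methylphenyl)methyl]-2,4,6-trihydroxyphenyl}ethan-1-one (CNP0184345.0) | CCCC(=O)c1c(O)c(C)c(OC)c(Cc2c(O)c(Cc3c(O)c(C)c(OC)c(C(=O)CCC)c3O)c(O)c(C(C)=O)c2O)c1O | target

Total step count: 6.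
Longest linear sequence: 5 steps (steps 1, 2, 3, 4 and 6).

Steps most likely to fail

Step 6. At 90 °C the methylene bridges may exchange: either diarylmethane unit can release a quinone methide by retro-Michael cleavage, which would scramble the arms. The quinone methide may also condense with itself before it is captured. The fallback sets out from 12 and 11 and avoids heat. N-Methylation of 12 (MeI, acetone, rt) should give the benzylic trimethylammonium iodide F1. Stirring F1 with 11 and NaHCO3 in DMF at 0–20 °C should then release 13 from the ammonium phenoxide by loss of trimethylamine, and capture by 11 returns to the route at 14.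

Step 2. The two acylation sites may be used very unevenly, or the regioisomers may co-elute, so that the route runs short of one ketone. The fallback sets out from 3 and replaces the acylation of an unsymmetrical arene by one of a symmetrical arene, followed by regiocontrolled O-methylation. Ether cleavage of 3 (BBr3, CH2Cl2, −78 °C → rt) gives 2-methylbenzene-1,3,5-triol F2, which is also a catalogue compound. Its two ring CH positions are equivalent, so Friedel–Crafts butanoylation (PrCOCl, AlCl3, PhNO2, rt) should give a single ketone, 1-(2,4,6-trihydroxy-3-methylphenyl)butan-1-one F3. Methylation of its para-OH, the most acidic one and the only one free of hydrogen bonding to the ketone (Me2SO4, 1 equiv, K2CO3, acetone, rt), comes back to 7. For the other ketone, F3 is tosylated at the para-OH and at the less hindered ortho-OH (TsCl, 2 equiv, K2CO3, acetone) to 1-[2-hydroxy-3-methyl-4,6-bis(tosyloxy)phenyl]butan-1-one F4. The remaining OH next to the ring methyl is methylated (Me2SO4, K2CO3, acetone, reflux) to 1-[2-methoxy-3-methyl-4,6-bis(tosyloxy)phenyl]butan-1-one F5, and removal of the sulfonates (KOH, aq. EtOH, reflux) comes back to 6.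

Step 4. The core may be alkylated at both of its ring CH positions, and the very labile quinone methide 10 may be lost to self-capture. The fallback sets out from 9 and 6 and reverses the roles of the partners, so that 8 is not needed. Aminomethylation of one ring CH of 9 (CH2(NMe2)2, 1.0 equiv, THF, −20 °C, the zwitterion precipitating) should give 1-{3-[(dimethylamino)methyl]-2,4,6-trihydroxyphenyl}ethan-1-one F6. Heating F6 with an excess of 6 (3 equiv, 1,4-dioxane, 90 °C, Ar sweep) then generates the quinone methide on the core. It is captured by the single ring CH of 6, between its two OH groups, which comes back to the route at 11; a second alkylation of the core is excluded by construction.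

Further compounds

F1 | step 6 | 1-(3-butanoyl-2,4-dihydroxy-6-methoxy-5-methylphenyl)-N,N,N-trimethylmethanaminium iodide | CCCC(=O)c1c(O)c(C)c(OC)c(C[N+](C)(C)C)c1O.[I-]
F2 | step 2 | 2-methylbenzene-1,3,5-triol | Cc1c(O)cc(O)cc1O
F3 | step 2 | 1-(2,4,6-trihydroxy-3-methylphenyl)butan-1-one | CCCC(=O)c1c(O)c(C)c(O)cc1O
F4 | step 2 | 1-[2-hydroxy-3-methyl-4,6-bis(tosyloxy)phenyl]butan-1-one | CCCC(=O)c1c(O)c(C)c(OS(=O)(=O)c2ccc(C)cc2)cc1OS(=O)(=O)c1ccc(C)cc1
F5 | step 2 | 1-[2-methoxy-3-methyl-4,6-bis(tosyloxy)phenyl]butan-1-one | CCCC(=O)c1c(OC)c(C)c(OS(=O)(=O)c2ccc(C)cc2)cc1OS(=O)(=O)c1ccc(C)cc1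
F6 | step 4 | 1-{3-[(dimethylamino)methyl]-2,4,6-trihydroxyphenyl}ethan-1-one | CC(=O)c1c(O)cc(O)c(CN(C)C)c1O
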